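A one-step world gives one product, but this flask shares its substrate out in a race. In the amber run side product A stands flat from the first reading, near 63.4 %, while target climbs from 3.3 % to 12.0 %. So I read the early hours as two branches. Substrate plus second reagent gives side product A, and substrate plus coupling partner gives a simulated intermediate, each one to one.

all flasks: substrate 0.25 M
- red: coupling partner 0.375 M; second reagent 0.225 M; temperature 10 °C; run made earlier
- amber: coupling partner 0.19 M; second reagent 0.225 M; temperature 25 °C; run made earlier
- ochre: coupling partner 0.28 M; second reagent 0.225 M; temperature 10 °C; run made earlier
- noon: coupling partner 0.375 M; second reagent 0.225 M (in portions, 3, over 30 h); temperature 25 °C; first portion at the start, last at 30 h; time 3.0 d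
- midnight: coupling partner 0.375 M (fed, over 30 h); second reagent 0.225 M; temperature 25 °C; all else is in the flask from the start; the feed brings no volume worth counting; time 3.0 d
- spring: coupling partner 0.375 M; second reagent 0.225 M; temperature 25 °C; everything together at the start; time 3.0 d
- winter: coupling partner 0.375 M (fed, over 8.0 h); second reagent 0.225 M; temperature 25 °C; all else is in the flask from the start; the feed brings no volume worth counting; time 3.0 d
- autumn: coupling partner 0.375 M; second reagent 0.225 M (fed, over 30 h); the addition at 5 °C, then warmed to 25 °C; the feed brings no volume worth counting; time 3.0 d

| run | time / d | target / % | side product A / % |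
|---|---|---|---|
| red | 0.833 | 6.2 | 41.5 |
| red | 2.00 | 10.4 | 41.6 |
| red | 4.00 | 14.5 | 43.3 |
| red | 6.00 | 18.1 | 42.8 |
| amber | 0.250 | 3.3 | 63.6 |
| amber | 0.500 | 4.3 | 64.0 |
| amber | 1.25 | 8.2 | 63.0 |
| amber | 3.00 | 12.0 | 62.8 |
| ochre | 1.67 | 7.6 | 49.8 |
| ochre | 4.00 | 11.9 | 49.0 |
| ochre | 5.00 | 13.6 | 49.8 |
| ochre | 6.00 | 14.3 | 49.7 |

(readings scatter by 0.5 percentage points)

- which flask leads in share of target in target plus side product A ("all alike" within 1.5 percentage points) (noon / midnight / spring / winter / autumn / all alike)
- share of target in target plus side product A at the end, noon
- share of target in target plus side product A at the end, midnight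
- share of target in target plus side product A at the end, spring
- share of target in target plus side product A at the end, winter
- share of target in target plus side product A at the end, autumn

- the earlier runs were read with a standard deviation of 0.5 percentage points

I want s, the rate ratio of the two branches (a selectivity factor), and two ways lead to it from amber. The frozen way holds the charges fixed, so side product A over the rest equals s[second reagent]/[coupling partner], which gives 1.46. The integrated way divides one rate law by the other, so substrate and time drop out and [second reagent]/charge = ([coupling partner]/charge)^s, which gives 1.85.

The two part, and the frozen way cheats: in amber second reagent falls to 29.6 % of its charge, further than coupling partner, which falls to 51.8 %, so the ratio it holds fixed does not stay. The integrated way also passes a test at 10 °C on different charges: red gives 1.31 and ochre 1.34. Both lie below the amber value, read at 25 °C.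

Target goes on rising after side product A stops, so I assume the intermediate is finished by second reagent. What matters is then the leftover, the second reagent not spent on side product A when substrate is gone. For spring the law is implicit in side product A. I start from the frozen split, 0.131 M, and average it once with what the law returns, which gives 0.123 M, or 49.0 % of the substrate. The leftover in spring is 0.102 M. In spring the reading to watch is therefore side product A in the first hours.

The forecast puts autumn first, with 34 % there, 27.5 % in spring, 26 % in noon, 8.5 % in winter and 2.5 % in midnight. It starts from “a fast competition for the second reagent”, in which partner plus reagent gives the intermediate, and that intermediate then gives target with substrate. My race is for substrate instead, and I finish the intermediate with second reagent.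

    substrate + coupling partner → intermediate (k = 0.00312 M⁻¹ s⁻¹, Ea = 48.0 kJ mol⁻¹)
    second reagent + intermediate → target (k = 7.01 × 10⁻⁵ M⁻¹ s⁻¹, Ea = 62.0 kJ mol⁻¹)
    substrate + second reagent → side product A (k = 0.00589 M⁻¹ s⁻¹, Ea = 64.0 kJ mol⁻¹)
    second reagent + target → over-reaction product (k = 2.49 × 10⁻⁵ M⁻¹ s⁻¹, Ea = 59.0 kJ mol⁻¹)
    substrate + target → side product B (k = 1.44 × 10⁻⁴ M⁻¹ s⁻¹, Ea = 75.0 kJ mol⁻¹)
    target ⇌ isomer of the product (K = 0.373, k = 8.13 × 10⁻⁵ s⁻¹, Ea = 97.0 kJ mol⁻¹, ΔH = −11.0 kJ mol⁻¹)
    (constants at 25 °C)

The shares end at 88.8 % in autumn, 57.7 % in noon, 27.9 % in spring, 2.17 % in winter and 0.492 % in midnight, so autumn leads as forecast, while noon and autumn stand well above the forecast. Spring holds 48.9 % side product A, a leftover of 0.103 M against my 0.102 M. The neighbour of midnight with 1.0 M of substrate charges coupling partner and second reagent together at 0.600 M, less than its substrate, so I reckon no leftover and 0.400 M of substrate remaining. That neighbour ends with substrate at 40.0 % of its charge, second reagent at 0 % of its own charge and target at 0 % of the substrate charged.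

All runs were computed with constants of no real substance; noise was put on by code.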